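**Plan**
- Retrosynthesis: the C13 methylene of the target is traced back to a ketone. The ester carbon C1 and the C12 methylene are then rejoined as the C1–C2 ring bond of a 2-acylcyclododecanone (a retro-Claisen opening in the forward sense). Last, the C12–C13 bond is cut into the morpholine enamine of cyclododecanone and hexadecanoyl chloride.
- Enabling feature: C1–C12 of the unbranched C28 acyl chain coincide with the twelve ring carbons of cyclododecanone (ring C=O = C1), and C13–C28 with a palmitoyl unit.
- Forward order: enamine formation; C-acylation (C12–C13 bond, no ring closed); ring opening by benzyl alkoxide, which installs the benzyl ester directly; tosylhydrazone; reduction of C13=O to CH2.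
- Stereochemistry: none to set. The one stereocentre met on the way (C2 of the diketone) is racemic and disappears on ring opening.

Key step: step 2

Remark on the chemistry: benzyl octacosanoate has no stereogenic element, so the "single enantiomer" is the one achiral compound and no step has to control configuration.

**Route**

Step 1
Reactants: 1 cyclododecanone; 2 morpholine
Product: 3 4-(cyclododec-1-en-1-yl)morpholine
Conditions: morpholine (3 equiv), TsOH·H2O (cat.), toluene, reflux, Dean–Stark; vacuum distillation, used at once
Reagents that add atoms: none
Why: Stork enamine formation (acid-catalysed condensation of a ketone with a secondary amine) should be driven to completion by azeotropic removal of water, the excess of amine compensating for the sluggish large-ring ketone; the ring double-bond geometry of 3 is irrelevant to what follows.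

Step 2
Reactants: 3 4-(cyclododec-1-en-1-yl)morpholine; 4 hexadecanoyl chloride
Product: 6 2-hexadecanoylcyclododecan-1-one (racemic), via C-acylated enamine 5 (not isolated)
Conditions: Et3N (1.2 equiv), CHCl3, slow addition of 4 at 0 °C, then 35 °C; then 10% aq HCl, 40 °C
Reagents that add atoms: water, O
Why: The nucleophilic β-carbon of enamine 3 attacks the acyl chloride, triethylamine removes the proton from the iminium stage to give the C-acylated enamine 5, and aqueous acid then hydrolyses 5 to the 1,3-diketone 6. The closest known reaction type is the Stork–Hünig acylation of cyclic ketone enamines with acid chlorides in the presence of a tertiary amine. No ring is closed: the single new skeletal bond joins the ring α-carbon (future C12) to the palmitoyl carbonyl (future C13). The new stereocentre at C2 of 6 is not controlled and need not be, since it is racemic, enolisable and becomes a methylene in step 3. The step needs C- rather than N- or O-acylation and mono- rather than bis-acylation; N-acylation of an enamine is reversible whereas C-acylation is not, and 5 is a vinylogous amide whose delocalised nitrogen lone pair leaves it too poor a nucleophile for a second acyl group. Slow addition of 4 into the enamine/amine solution keeps the acid chloride, and any ketene derived from it, scarce.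

Step 3
Reactants: 6 2-hexadecanoylcyclododecan-1-one; 7 benzyl alcohol
Product: 8 benzyl 13-oxooctacosanoate
Conditions: BnONa (0.2 equiv, from NaH), BnOH (10 equiv), toluene, 80 °C; AcOH quench
Reagents that add atoms: none
Why: Retro-Claisen alcoholysis of a 2-acylcycloalkanone: benzyl alkoxide should add to the ring carbonyl and the tetrahedral intermediate should fragment across the C1–C2 ring bond, expelling the acyclic ketone enolate, so that the ring carbonyl becomes the benzyl ester C1 and the ring α-carbon the C12 methylene; opening is expected to be favoured over acyl transfer from the side-chain carbonyl by release of the transannular strain of the twelve-membered ring, and is held on the open side by the large excess of benzyl alcohol with only catalytic base.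

Step 4
Reactants: 8 benzyl 13-oxooctacosanoate
Product: 9 benzyl 13-[2-(4-methylbenzenesulfonyl)hydrazinylidene]octacosanoate
Conditions: TsNHNH2 (1.1 equiv), AcOH (cat.), 4 Å MS, THF, 50 °C
Reagents that add atoms: p-toluenesulfonyl hydrazide, Cc1ccc(cc1)S(=O)(=O)NN
Why: Acid-catalysed condensation of the unhindered dialkyl ketone with tosylhydrazide (tosylhydrazone formation) should be clean, the weakly nucleophilic sulfonyl hydrazide leaving the benzyl ester untouched in an alcohol-free medium; the C=N geometry (E/Z mixture) is of no consequence.

Step 5
Reactants: 9 benzyl 13-[2-(4-methylbenzenesulfonyl)hydrazinylidene]octacosanoate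
Product: 12 benzyl octacosanoate, via N-boryl tosylhydrazine 10 (not isolated), via alkyldiazene 11 (not isolated)
Conditions: catecholborane (1.5 equiv), CHCl3, 0 °C → rt; then NaOAc·3H2O (3 equiv), reflux
Reagents that add atoms: none
Why: Kabalka-type reductive deoxygenation of a tosylhydrazone: catecholborane hydroborates the C=N bond, acetate attack at boron triggers loss of sulfinate to the monoalkyldiazene, and this extrudes N2 to leave the C13 methylene, under conditions in which catecholborane does not reduce the ester and nothing hydrogenolyses the benzyl group.

**Compound list**
1 | cyclododecanone | O=C1CCCCCCCCCCC1 | starting material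
2 | morpholine | C1COCCN1 | starting material
3 | 4-(cyclododec-1-en-1-yl)morpholine (ring double-bond geometry undefined) | C1(N2CCOCC2)=CCCCCCCCCCC1 | intermediate
4 | hexadecanoyl chloride | CCCCCCCCCCCCCCCC(=O)Cl | starting material
5 | 1-[2-(morpholin-4-yl)cyclododec-1-en-1-yl]hexadecan-1-one | CCCCCCCCCCCCCCCC(=O)C1=C(N2CCOCC2)CCCCCCCCCC1 | intermediate (not isolated)
6 | 2-hexadecanoylcyclododecan-1-one (racemic, enolisable) | CCCCCCCCCCCCCCCC(=O)C1CCCCCCCCCCC1=O | intermediate
7 | benzyl alcohol | OCc1ccccc1 | starting material
8 | benzyl 13-oxooctacosanoate | CCCCCCCCCCCCCCCC(=O)CCCCCCCCCCCC(=O)OCc1ccccc1 | intermediate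
9 | benzyl 13-[2-(4-methylbenzenesulfonyl)hydrazinylidene]octacosanoate (E/Z mixture) | CCCCCCCCCCCCCCCC(=NNS(=O)(=O)c1ccc(C)cc1)CCCCCCCCCCCC(=O)OCc1ccccc1 | intermediate
10 | benzyl 13-[1-(1,3,2-benzodioxaborol-2-yl)-2-(4-methylbenzenesulfonyl)hydrazinyl]octacosanoate | CCCCCCCCCCCCCCCC(N(B1Oc2ccccc2O1)NS(=O)(=O)c1ccc(C)cc1)CCCCCCCCCCCC(=O)OCc1ccccc1 | intermediate (not isolated)
11 | benzyl 13-diazenyloctacosanoate | CCCCCCCCCCCCCCCC(N=N)CCCCCCCCCCCC(=O)OCc1ccccc1 | intermediate (not isolated)
12 | benzyl octacosanoate | CCCCCCCCCCCCCCCCCCCCCCCCCCCC(=O)OCc1ccccc1 | target

Total step count: 5
Longest linear sequence: 5 steps (1 → 3 → 6 → 8 → 9 → 12)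

**Steps most likely to fail, with fallbacks**

Step 3. The alkoxide may add to the side-chain carbonyl instead of the ring carbonyl, so that acyl transfer takes the place of ring opening. The reaction may also stall because the base is tied up as the unreactive diketone enolate. Fallback, setting out from 6: cleavage with KOH in aqueous ethanol at reflux, where formation of the carboxylate makes the opening irreversible, followed by acidification with HCl to 13-oxooctacosanoic acid F1. Steglich esterification of F1 with benzyl alcohol 7 (DCC, cat. DMAP, CH2Cl2) should then return to the route at 8.

Step 2. Triethylamine may dehydrochlorinate 4 to a ketene, which can dimerise or add to the enamine in a [2+2] sense and reopen with ring enlargement instead of giving the 2-acyl ketone. Adventitious hydrolysis of the moisture-sensitive enamine is a second loss channel. Fallback, setting out from 4 and 1, without an enamine: 4 should be converted with 1H-benzotriazole and Et3N in CH2Cl2 into 1-(1H-benzotriazol-1-yl)hexadecan-1-one F2, an acyl donor that does not form a ketene. F2 should then C-acylate cyclododecanone 1 under soft-enolisation conditions (MgBr2·OEt2, i-Pr2NEt, CH2Cl2, rt) through the chelated magnesium enolate, returning to the route at 6.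

Step 5. Hydride delivery to the hindered C=N flanked by two long chains may be slow, and the acetate-induced decomposition may divert to base-induced elimination giving alkene instead of reduction. Fallback, setting out from 8, with the deoxygenation moved to the acid level: saponification with KOH in diethylene glycol, then hydrazine hydrate with heating to about 195 °C and distillation of water (Huang-Minlon Wolff–Kishner reduction), and acidification with HCl, should give octacosanoic acid F3. Fischer esterification of F3 with benzyl alcohol 7 (cat. TsOH, toluene, Dean–Stark) should return to the route at 12.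

**Further compounds**
F1 | step 3 | 13-oxooctacosanoic acid | CCCCCCCCCCCCCCCC(=O)CCCCCCCCCCCC(=O)O
F2 | step 2 | 1-(1H-benzotriazol-1-yl)hexadecan-1-one | CCCCCCCCCCCCCCCC(=O)n1nnc2ccccc21
F3 | step 5 | octacosanoic acid | CCCCCCCCCCCCCCCCCCCCCCCCCCCC(=O)O
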